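The runs were computed with made-up constants; scatter was added.

common to all: starting complex 0.050 M

| run | incoming ligand | leaving ligand | remark | time |
|---|---|---|---|---|
| north | 0.015 M | 0.10 M | run made earlier |  |
| north-east | 0.091 M | 0.10 M | run made earlier |  |
| dawn | 0.0250 M | 0.100 M |  | 8.0 h |
| spring | 0.0500 M | 0.100 M |  | 8.0 h |
| autumn | 0.150 M | 0.100 M |  | 8.0 h |

- north (time / h: complex with two exchanged / %, complex with three exchanged / %): 0.667: 6.1, 0.2; 2.00: 9.5, 0.1; 4.00: 10.7, 0.8; 6.00: 10.0, 1.4; 8.00: 9.9, 1.3
- north-east (time / h: complex with two exchanged / %, complex with three exchanged / %): 0.667: 36.0, 5.4; 1.33: 32.1, 10.6; 2.50: 24.3, 18.4; 4.00: 17.8, 25.3; 8.00: 8.8, 34.3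

(each reading ± 0.3 percentage points)

- the numbers in the tables scatter with a standard deviation of 0.3 percentage points

* complex with two exchanged at the end, in percent of the starting complex charged, for each flask in turn (dawn, spring, autumn)

The north run cannot hold more than 15.0% of complex with two exchanged, since each such complex takes two incoming ligands and 0.015 M was charged against 0.050 M of starting complex. You might blame ligand supply, but in the north-east run the two products reach just 43.1% at 8.00 h, with 0.0307 M of incoming ligand free by a count of these two products. So part of the starting complex stands outside these two products while, by that count, incoming ligand is left. Divide the share in the two products by the share outside them, then by the incoming ligand charged. The north-east run gives 8.32 /M and the north run 8.41 /M. These are separate runs at different charges of incoming ligand, with starting complex and leaving ligand as in dawn, spring and autumn, so the agreement is a check, and I carry this number as the capture odds.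

For dawn, spring and autumn it gives captured shares of 17.2%, 29.4% and 55.5%. Next comes the drain. In the north-east run, the readings of complex with two exchanged fall on average at 0.192 /h after 0.667 h, while free ligand, by the same count, falls from 0.0469 M to 0.0307 M. Taken as a pseudo-first-order decay whose rate follows the mean of that ligand, this reads 4.95 /M/h. Assuming the whole captured share stands as complex with two exchanged at 0.667 h, and holding each flask's ligand at its value after capture, my survivors are 13.0%, 13.9% and 1.80%.

The weak link is that frozen ligand: each drained complex takes one more. Lowering the ligand by half the drained amount, I commit to 13.5%, 16.0% and 2.93%. The forecast stands higher than mine in each flask, at 15%, 19% and 6%, and for autumn it expects “a large early burst, then fast drainage leaves about 6%”.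

The flasks end at 13.1%, 14.5% and 2.16%, within the forecast's margin.

    complex with one exchanged + incoming ligand → leaving ligand + complex with two exchanged (k = 3.92 /M/min)
    starting complex + incoming ligand → leaving ligand + complex with one exchanged (k = 0.753 /M/min)
    complex with two exchanged + incoming ligand → leaving ligand + complex with three exchanged (k = 0.0941 /M/min)
    leaving ligand + starting complex → side product (k = 0.254 /M/min)
    2 starting complex → self-condensation product (k = 0.914 /M/min)

In spring at 8.00 h, starting complex stands at 0%, while side product holds 30.1% and self-condensation product, each counted as two, holds 40.4%. The capture odds read back from spring's 14.5% plus 15.0% of complex with three exchanged are 8.36 /M, beside the carried 8.32 /M. Autumn, with 2.16% plus 54.1%, reads 8.58 /M.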